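The flavone is cut through ring C at O1–C8a, C4–C4a and O1–C2. Ring A carries O1 (on C8a) and the C4 carbonyl (on C4a) on adjacent carbons, with the side chain on C8 next to C8a, so an aryne spanning C8a–C4a can take up the oxygen and the carbon of a carboxyl group at once. In one operation the aryne from silyl triflate 24 inserts into the C–O bond of arylpropiolic acid 29 and the resulting ortho-hydroxyaryl ynone closes ring C, giving the fully methoxymethyl (MOM)-protected flavone 32. Precursor 24 is a pentasubstituted ortho-trimethylsilyl aryl triflate of ring A that already bears the enantiopure, MOM-protected side chain.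

Key step: step 15

Remark: the side-chain stereocentre is R in the target because CH2Ar ranks above the hydroxyalkyl arm and below isopropenyl. The same spatial arrangement is S in 7–11 and 21, where that carbon carries C=O, CH2O, CH2I or CH2Zn. Epoxide 8 is formed as both epimers at the oxirane carbon, which is no longer a stereocentre after step 4.

**Fragment 1: side-chain iodide 11**

Step 1
Reactants: 1 (S)-4-benzyl-1,3-oxazolidin-2-one; 2 3-methylbut-2-enoyl chloride
Product: 4 (4S)-4-benzyl-3-(3-methylbut-2-enoyl)-1,3-oxazolidin-2-one, via lithium oxazolidinide 3 (not isolated)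
Conditions: n-BuLi, THF, −78 °C; then 2, −78 → 0 °C
Reagents that add atoms: none
Why: N-acylation of the lithiated auxiliary by an acid chloride at low temperature is the standard entry to N-enoyl oxazolidinones and avoids the amine-induced ketene pathway that would deconjugate the enoyl group.

Step 2
Reactants: 4 (4S)-4-benzyl-3-(3-methylbut-2-enoyl)-1,3-oxazolidin-2-one; 5 prenyl bromide (1-bromo-3-methylbut-2-ene)
Product: 7 (4S)-4-benzyl-3-[(2S)-5-methyl-2-(prop-1-en-2-yl)hex-4-enoyl]-1,3-oxazolidin-2-one, via sodium dienolate 6 (not isolated)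
Conditions: NaN(SiMe3)2, THF, −78 °C; then 5, −78 → −40 °C
Reagents that add atoms: none
Why: Evans asymmetric alkylation in its deconjugative form: γ-deprotonation gives the chelated Z-dienolate, which is alkylated at the α-carbon on the face opposite the benzyl group, and this sets the only stereocentre of the target (2S here, R in the target).

Step 3
Reactants: 7 (4S)-4-benzyl-3-[(2S)-5-methyl-2-(prop-1-en-2-yl)hex-4-enoyl]-1,3-oxazolidin-2-one
Product: 8 (4S)-4-benzyl-3-{(2S)-2-[(3,3-dimethyloxiran-2-yl)methyl]-3-methylbut-3-enoyl}-1,3-oxazolidin-2-one (both oxirane epimers)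
Conditions: mCPBA (1.05 equiv), NaHCO3, CH2Cl2, 0 °C
Reagents that add atoms: mCPBA (O=C(OO)c1cccc(Cl)c1)
Why: Prilezhaev epoxidation should be faster at the electron-rich trisubstituted alkene than at the 1,1-disubstituted alkene, which is further deactivated by the neighbouring acyl carbon.

Step 4
Reactants: 8 epoxy imide
Product: 9 (2S)-5-methyl-2-(prop-1-en-2-yl)hexane-1,5-diol
Conditions: LiAlH4, THF, 0 → 40 °C; then H2O, aq. NaOH
Reagents that add atoms: none
Why: LiAlH4 reductively cleaves the imide to the primary alcohol (auxiliary recovered) and opens the trisubstituted epoxide by hydride attack at its less hindered carbon, so both epoxide epimers converge on one tertiary alcohol while the α-stereocentre is not touched.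

Step 5
Reactants: 9 (2S)-5-methyl-2-(prop-1-en-2-yl)hexane-1,5-diol
Product: 10 (5S)-5-(iodomethyl)-2,6-dimethylhept-6-en-2-ol
Conditions: I2, PPh3, imidazole, CH2Cl2, 0 °C
Reagents that add atoms: iodine (II)
Why: Appel-type iodination activates only the unhindered primary hydroxyl as its alkoxyphosphonium salt, which iodide displaces by SN2 at a carbon that is not the stereocentre, while the tertiary alcohol stays unreacted.

Step 6
Reactants: 10 (5S)-5-(iodomethyl)-2,6-dimethylhept-6-en-2-ol
Product: 11 (3S)-3-(iodomethyl)-6-(methoxymethoxy)-2,6-dimethylhept-1-ene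
Conditions: MOMCl, NaI, i-Pr2NEt, DME, 40 °C
Reagents that add atoms: chloromethyl methyl ether (COCCl)
Why: Williamson-type acetalization of the hindered tertiary alcohol by iodomethyl methyl ether formed in the flask; NaCl precipitates from DME, so no chloride remains to exchange with the primary iodide.

**Fragment 2: ring A iodide 20**

Step 7
Reactants: 12 phloroglucinol
Product: 13 3,5-bis(methoxymethoxy)phenol
Conditions: MOMCl (2 equiv), i-Pr2NEt, THF/DMF, 0 °C → rt; chromatography
Reagents that add atoms: chloromethyl methyl ether (COCCl)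
Why: Statistical O-alkylation of a threefold symmetric triol, from which the bis-ether is separated from the mono- and tris-ethers; this is acceptable as the first step from a bulk chemical.

Step 8
Reactants: 13 3,5-bis(methoxymethoxy)phenol
Product: 14 3,5-bis(methoxymethoxy)phenyl N-isopropylcarbamate
Conditions: i-PrNCO, Et3N (cat.), CH2Cl2, rt
Reagents that add atoms: isopropyl isocyanate (CC(C)N=C=O)
Why: Base-catalysed addition of the phenol to an isocyanate gives an N-monoalkyl carbamate, chosen because it is a strong ortho director after N-silylation and can later be removed under mild base by isocyanate elimination.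

Step 9
Reactants: 14 3,5-bis(methoxymethoxy)phenyl N-isopropylcarbamate
Product: 20 2-iodo-3,5-bis(methoxymethoxy)-6-(trimethylsilyl)phenyl N-isopropylcarbamate, via N-silyl carbamate 15 (not isolated), via aryllithium 16 (not isolated), via N-silyl arylsilane 17 (not isolated), via silylated aryllithium 18 (not isolated), via N-silyl aryl iodide 19 (not isolated)
Conditions: TBSOTf, TMEDA, Et2O, 0 °C → rt; n-BuLi (2.1 equiv), −78 °C; TMSCl (1.1 equiv), −78 → −40 °C; n-BuLi (1.3 equiv), −78 °C; ICH2CH2I, −78 °C → rt; aq. NH4Cl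
Reagents that add atoms: chlorotrimethylsilane (C[Si](C)(C)Cl); 1,2-diiodoethane (ICCI)
Why: Two consecutive directed ortho-metalations in one flask: the in situ N-silylated carbamate and a neighbouring acetal oxygen direct the first lithiation to the carbon between them (future C4a), silicon then blocks that site so that the second lithiation goes to the other carbamate-flanked carbon (future C8) in preference to the site between the two weaker acetal directors, 1,2-diiodoethane delivers iodine there without exposing the arylsilane to free iodine, and the N–Si bond, kept intact between the two metalations, is hydrolysed only on work-up.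

**Union of fragments 1 and 2, aryne precursor**

Step 10
Reactants: 20 2-iodo-3,5-bis(methoxymethoxy)-6-(trimethylsilyl)phenyl N-isopropylcarbamate; 11 (3S)-3-(iodomethyl)-6-(methoxymethoxy)-2,6-dimethylhept-1-ene
Product: 22 2-[(2R)-5-(methoxymethoxy)-5-methyl-2-(prop-1-en-2-yl)hexyl]-3,5-bis(methoxymethoxy)-6-(trimethylsilyl)phenyl N-isopropylcarbamate, via alkylzinc iodide 21 (not isolated)
Conditions: 11 (1.4 equiv), Zn dust (activated by BrCH2CH2Br, TMSCl), LiCl, THF, 40 °C; then 20, Pd(OAc)2, SPhos, THF/NMP, 50 °C
Reagents that add atoms: none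
Why: Negishi coupling: zinc inserts into the primary C–I bond without touching the β-stereocentre, a bulky biarylphosphine palladium catalyst couples primary alkylzinc halides with di-ortho-substituted aryl iodides with reductive elimination faster than β-hydride elimination, and alkylzinc iodides tolerate a carbamate N–H.

Step 11
Reactants: 22 side-chain-bearing silyl carbamate
Product: 24 2-[(2R)-5-(methoxymethoxy)-5-methyl-2-(prop-1-en-2-yl)hexyl]-3,5-bis(methoxymethoxy)-6-(trimethylsilyl)phenyl trifluoromethanesulfonate, via silylphenol 23 (not isolated)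
Conditions: DBU, Et2NH, MeCN, 40 °C; then PhNTf2, rt
Reagents that add atoms: N-phenylbis(trifluoromethanesulfonimide) (O=S(=O)(N(c1ccccc1)S(=O)(=O)C(F)(F)F)C(F)(F)F)
Why: E1cB cleavage of the N–H carbamate (isopropyl isocyanate is lost and trapped by Et2NH as a urea) releases the hindered phenoxide, which is triflated in the same flask by a mild triflyl donor, so neither acid nor fluoride touches the C–Si bond or the acetals.

**Fragment 3: arylpropiolic acid 29**

Step 12
Reactants: 25 2,4-dihydroxybenzaldehyde
Product: 26 2,4-bis(methoxymethoxy)benzaldehyde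
Conditions: MOMCl (3 equiv), i-Pr2NEt, CH2Cl2, 0 → 40 °C
Reagents that add atoms: chloromethyl methyl ether (COCCl)
Why: Exhaustive O-alkylation of both phenols, the hydrogen-bonded ortho hydroxyl needing the excess reagent and gentle warming.

Step 13
Reactants: 26 2,4-bis(methoxymethoxy)benzaldehyde
Product: 27 1-(2,2-dibromoethenyl)-2,4-bis(methoxymethoxy)benzene
Conditions: CBr4, PPh3, Et3N, CH2Cl2, 0 °C
Reagents that add atoms: carbon tetrabromide (BrC(Br)(Br)Br)
Why: Corey–Fuchs dibromo-olefination (Wittig-type reaction of Ph3P=CBr2 with the aldehyde), with Et3N buffering the medium so that the acetals survive.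

Step 14
Reactants: 27 1-(2,2-dibromoethenyl)-2,4-bis(methoxymethoxy)benzene
Product: 29 3-[2,4-bis(methoxymethoxy)phenyl]prop-2-ynoic acid, via lithium acetylide 28 (not isolated)
Conditions: n-BuLi (2.1 equiv), THF, −78 °C; CO2; cold dilute HCl to pH 3
Reagents that add atoms: carbon dioxide (O=C=O)
Why: Second stage of the Corey–Fuchs sequence: bromine–lithium exchange and Fritsch–Buttenberg–Wiechell rearrangement give the lithium acetylide, which is carboxylated in the flask, and the acid is isolated cold and used promptly to avoid self-catalysed acetal loss.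

**Key step and end game**

Step 15
Reactants: 24 ring A silyl triflate; 29 3-[2,4-bis(methoxymethoxy)phenyl]prop-2-ynoic acid
Product: 32 2-[2,4-bis(methoxymethoxy)phenyl]-5,7-bis(methoxymethoxy)-8-[(2R)-5-(methoxymethoxy)-5-methyl-2-(prop-1-en-2-yl)hexyl]-4H-chromen-4-one, via aryne 30 (not isolated), via hydroxyaryl ynone 31 (not isolated)
Conditions: 29 (2 equiv), CsF (5 equiv), 18-crown-6, THF, 70 °C, sealed tube
Reagents that add atoms: none
Why: Proposed new method: fluoride removes Me3Si from 24 and triflate departs to give aryne 30; the cesium carboxylate of 29 adds through oxygen to C8a, the aryl anion at C4a attacks the ester carbonyl it now carries, and the four-membered adduct opens to the phenoxide of ynone 31 (C8a–O1 and C4a–C4 formed), the closest known reaction type being aryne insertion into the C–O bond of simple carboxylic acids to give ortho-hydroxyaryl ketones. Ring C then closes by 6-endo-dig oxa-Michael addition of O1 to C2, the known base-mediated flavone closure of ortho-hydroxyaryl ynones, which is expected to be favoured over 5-exo-dig (aurone) closure for an aryl ynone under anhydrous fluoride. What is untested is the merger of both events with an arylpropiolic acid on a trisubstituted, unsymmetrical aryne. The required regiochemistry rests on the C5 methoxymethoxy group, whose inductive pull distorts the aryne so that the nucleophile enters at the distal C8a and negative charge builds at C4a, which places the chain at C8 and not at C6. Aprotic THF and an excess of carboxylate should favour acyl transfer over protonation of the C4a anion and bimolecular capture over an intramolecular ene reaction with the isopropenyl group. No stereocentre is formed, and the existing one is remote from all reacting centres.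

Step 16
Reactants: 32 pentakis(methoxymethyl)-protected flavone
Product: 33 2-(2,4-dihydroxyphenyl)-5,7-dihydroxy-8-[(2R)-5-hydroxy-5-methyl-2-(prop-1-en-2-yl)hexyl]-4H-chromen-4-one (target)
Conditions: HCl (2 M), MeOH/THF, 40 °C
Reagents that add atoms: none
Why: Acid-catalysed transacetalization to methanol removes the four aryl and the one tertiary alkyl methoxymethyl ether as dimethoxymethane at a temperature chosen to stay below alkene protonation, and the stereocentre is not involved.

**Compound list**

1 | (S)-4-benzyl-1,3-oxazolidin-2-one | O=C1N[C@@H](Cc2ccccc2)CO1 | starting material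
2 | 3-methylbut-2-enoyl chloride | CC(C)=CC(=O)Cl | starting material
3 | lithium (S)-4-benzyl-2-oxo-1,3-oxazolidin-3-ide (formed in situ) | [Li]N1C(=O)OC[C@@H]1Cc1ccccc1 | intermediate
4 | (4S)-4-benzyl-3-(3-methylbut-2-enoyl)-1,3-oxazolidin-2-one | CC(C)=CC(=O)N1C(=O)OC[C@@H]1Cc1ccccc1 | intermediate
5 | prenyl bromide (1-bromo-3-methylbut-2-ene) | CC(C)=CCBr | starting material
6 | sodium Z-dienolate of 4 (formed in situ) | C=C(C)/C=C(\O[Na])N1C(=O)OC[C@@H]1Cc1ccccc1 | intermediate
7 | (4S)-4-benzyl-3-[(2S)-5-methyl-2-(prop-1-en-2-yl)hex-4-enoyl]-1,3-oxazolidin-2-one | C=C(C)[C@H](CC=C(C)C)C(=O)N1C(=O)OC[C@@H]1Cc1ccccc1 | intermediate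
8 | (4S)-4-benzyl-3-{(2S)-2-[(3,3-dimethyloxiran-2-yl)methyl]-3-methylbut-3-enoyl}-1,3-oxazolidin-2-one, both oxirane epimers | C=C(C)[C@H](CC1OC1(C)C)C(=O)N1C(=O)OC[C@@H]1Cc1ccccc1 | intermediate
9 | (2S)-5-methyl-2-(prop-1-en-2-yl)hexane-1,5-diol | C=C(C)[C@H](CCC(C)(C)O)CO | intermediate
10 | (5S)-5-(iodomethyl)-2,6-dimethylhept-6-en-2-ol | C=C(C)[C@H](CCC(C)(C)O)CI | intermediate
11 | (3S)-3-(iodomethyl)-6-(methoxymethoxy)-2,6-dimethylhept-1-ene | C=C(C)[C@H](CCC(C)(C)OCOC)CI | intermediate
12 | phloroglucinol | Oc1cc(O)cc(O)c1 | starting material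
13 | 3,5-bis(methoxymethoxy)phenol | COCOc1cc(O)cc(OCOC)c1 | intermediate
14 | 3,5-bis(methoxymethoxy)phenyl N-isopropylcarbamate | CC(C)NC(=O)Oc1cc(OCOC)cc(OCOC)c1 | intermediate
15 | 3,5-bis(methoxymethoxy)phenyl N-(tert-butyldimethylsilyl)-N-isopropylcarbamate (formed in situ) | CC(C)N(C(=O)Oc1cc(OCOC)cc(OCOC)c1)[Si](C)(C)C(C)(C)C | intermediate
16 | 2-lithio-3,5-bis(methoxymethoxy)phenyl N-(tert-butyldimethylsilyl)-N-isopropylcarbamate (formed in situ) | CC(C)N(C(=O)Oc1cc(OCOC)cc(OCOC)c1[Li])[Si](C)(C)C(C)(C)C | intermediate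
17 | 3,5-bis(methoxymethoxy)-2-(trimethylsilyl)phenyl N-(tert-butyldimethylsilyl)-N-isopropylcarbamate (formed in situ) | CC(C)N(C(=O)Oc1cc(OCOC)cc(OCOC)c1[Si](C)(C)C)[Si](C)(C)C(C)(C)C | intermediate
18 | 2-lithio-3,5-bis(methoxymethoxy)-6-(trimethylsilyl)phenyl N-(tert-butyldimethylsilyl)-N-isopropylcarbamate (formed in situ) | CC(C)N(C(=O)Oc1c([Li])c(OCOC)cc(OCOC)c1[Si](C)(C)C)[Si](C)(C)C(C)(C)C | intermediate
19 | 2-iodo-3,5-bis(methoxymethoxy)-6-(trimethylsilyl)phenyl N-(tert-butyldimethylsilyl)-N-isopropylcarbamate (formed in situ) | CC(C)N(C(=O)Oc1c(I)c(OCOC)cc(OCOC)c1[Si](C)(C)C)[Si](C)(C)C(C)(C)C | intermediate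
20 | 2-iodo-3,5-bis(methoxymethoxy)-6-(trimethylsilyl)phenyl N-isopropylcarbamate | CC(C)NC(=O)Oc1c(I)c(OCOC)cc(OCOC)c1[Si](C)(C)C | intermediate
21 | [(2S)-5-(methoxymethoxy)-5-methyl-2-(prop-1-en-2-yl)hexyl]zinc iodide (formed in situ) | C=C(C)[C@H](CCC(C)(C)OCOC)C[Zn]I | intermediate
22 | 2-[(2R)-5-(methoxymethoxy)-5-methyl-2-(prop-1-en-2-yl)hexyl]-3,5-bis(methoxymethoxy)-6-(trimethylsilyl)phenyl N-isopropylcarbamate | C=C(C)[C@H](CCC(C)(C)OCOC)Cc1c(OCOC)cc(OCOC)c([Si](C)(C)C)c1OC(=O)NC(C)C | intermediate
23 | 2-[(2R)-5-(methoxymethoxy)-5-methyl-2-(prop-1-en-2-yl)hexyl]-3,5-bis(methoxymethoxy)-6-(trimethylsilyl)phenol (formed in situ as its phenoxide) | C=C(C)[C@H](CCC(C)(C)OCOC)Cc1c(OCOC)cc(OCOC)c([Si](C)(C)C)c1O | intermediate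
24 | 2-[(2R)-5-(methoxymethoxy)-5-methyl-2-(prop-1-en-2-yl)hexyl]-3,5-bis(methoxymethoxy)-6-(trimethylsilyl)phenyl trifluoromethanesulfonate | C=C(C)[C@H](CCC(C)(C)OCOC)Cc1c(OCOC)cc(OCOC)c([Si](C)(C)C)c1OS(=O)(=O)C(F)(F)F | intermediate
25 | 2,4-dihydroxybenzaldehyde | O=Cc1ccc(O)cc1O | starting material
26 | 2,4-bis(methoxymethoxy)benzaldehyde | O=Cc1ccc(OCOC)cc1OCOC | intermediate
27 | 1-(2,2-dibromoethenyl)-2,4-bis(methoxymethoxy)benzene | BrC(Br)=Cc1ccc(OCOC)cc1OCOC | intermediate
28 | lithium [2,4-bis(methoxymethoxy)phenyl]acetylide (formed in situ) | [Li]C#Cc1ccc(OCOC)cc1OCOC | intermediate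
29 | 3-[2,4-bis(methoxymethoxy)phenyl]prop-2-ynoic acid | OC(=O)C#Cc1ccc(OCOC)cc1OCOC | intermediate
30 | 3-[(2R)-5-(methoxymethoxy)-5-methyl-2-(prop-1-en-2-yl)hexyl]-4,6-bis(methoxymethoxy)-1,2-didehydrobenzene (aryne, formed in situ) | C=C(C)[C@H](CCC(C)(C)OCOC)CC1=C(OCOC)C=C(OCOC)C#C1 | intermediate
31 | 1-{2-hydroxy-4,6-bis(methoxymethoxy)-3-[(2R)-5-(methoxymethoxy)-5-methyl-2-(prop-1-en-2-yl)hexyl]phenyl}-3-[2,4-bis(methoxymethoxy)phenyl]prop-2-yn-1-one (formed in situ as its phenoxide) | C=C(C)[C@H](CCC(C)(C)OCOC)Cc1c(OCOC)cc(OCOC)c(C(=O)C#Cc2ccc(OCOC)cc2OCOC)c1O | intermediate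
32 | 2-[2,4-bis(methoxymethoxy)phenyl]-5,7-bis(methoxymethoxy)-8-[(2R)-5-(methoxymethoxy)-5-methyl-2-(prop-1-en-2-yl)hexyl]-4H-chromen-4-one | C=C(C)[C@H](CCC(C)(C)OCOC)Cc1c(OCOC)cc(OCOC)c2c(=O)cc(-c3ccc(OCOC)cc3OCOC)oc12 | intermediate
33 | 2-(2,4-dihydroxyphenyl)-5,7-dihydroxy-8-[(2R)-5-hydroxy-5-methyl-2-(prop-1-en-2-yl)hexyl]-4H-chromen-4-one | C=C(C)[C@H](CCC(C)(C)O)Cc1c(O)cc(O)c2c(=O)cc(-c3ccc(O)cc3O)oc12 | target

**Step count**

Total: 16 steps. Longest linear sequence: 10 steps (steps 1–6, 10, 11, 15, 16).

**Steps most likely to fail**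

1. Step 15 (bears the label). What may go wrong:
- the aryne may be consumed intramolecularly by an ene reaction with the isopropenyl group before the carboxylate arrives;
- the C4a anion may be protonated before acyl transfer, stopping at the aryl ester;
- the propiolate may decarboxylate on heating;
- ring closure may take the 5-exo course.

Fallback (known reactions only; sets out from 14 through its aryllithium 16, draws on 21 and 29, and returns at 32 by way of 31): aryllithium 16, made as in the first half of step 9, is quenched with 1,2-diiodoethane to give the N-silyl aryl iodide F1 and, after aqueous NH4Cl, 2-iodo-3,5-bis(methoxymethoxy)phenyl N-isopropylcarbamate F2. Negishi coupling of F2 with alkylzinc iodide 21 under the conditions of step 10 should give the chain-bearing carbamate F3. In situ N-silylation to the N-silyl carbamate F4 and kinetic ortho-lithiation (n-BuLi, TMEDA, −78 °C) at the carbon between the carbamate and the C5 acetal give the aryllithium F5. F5 is acylated with the Weinreb amide F6, prepared from 29 with MeNHOMe·HCl, EDC·HCl and i-Pr2NEt, and work-up should release the ortho-carbamoyloxy ynone F7. DBU and Et2NH in MeCN at 40 °C then remove the carbamate as in step 11, and the phenoxide of 31 formed in this way closes to 32 by the same 6-endo cyclization without any aryne.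

2. Step 10. What may go wrong:
- slow oxidative addition or transmetalation at the doubly ortho-substituted iodide;
- β-hydride elimination from the alkylpalladium intermediate toward a conjugated diene;
- protonation of the organozinc by the carbamate N–H.

Fallback (sets out from 11 and 20, returns at 22): a B-alkyl Suzuki–Miyaura coupling replaces the zinc reagent. Iodine–lithium exchange on 11 (t-BuLi, 2.1 equiv, Et2O, −78 °C) gives the alkyllithium F8, which is trapped with B-methoxy-9-BBN as the lithium borinate F9. This ate complex is coupled with 20 using PdCl2(dppf), aqueous K3PO4 and DMF at room temperature to give 22. Should the carbamate be lost under the basic conditions, the product would be silylphenol 23, which lies on the route.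

3. Step 16. What may go wrong: protonation of the isopropenyl group with capture by the C7 hydroxyl (chroman formation), or ionization of the tertiary alcohol, before the last acetal is gone.

Fallback (sets out from 32, returns at 33): Brønsted-acid solvolysis is replaced by Lewis-acid-assisted thiolysis. ZnBr2 and n-PrSH in CH2Cl2 at 0 °C transfer each methoxymethyl group to sulfur within minutes, a known method that frees tertiary alcohols and phenols alike without a protic acid medium. It passes through no new isolable compound (entry F0).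

**Further compounds**

F1 | step 15 | N-(tert-butyldimethylsilyl) derivative of F2 (formed in situ) | CC(C)N(C(=O)Oc1cc(OCOC)cc(OCOC)c1I)[Si](C)(C)C(C)(C)C
F2 | step 15 | 2-iodo-3,5-bis(methoxymethoxy)phenyl N-isopropylcarbamate | CC(C)NC(=O)Oc1cc(OCOC)cc(OCOC)c1I
F3 | step 15 | 2-[(2R)-5-(methoxymethoxy)-5-methyl-2-(prop-1-en-2-yl)hexyl]-3,5-bis(methoxymethoxy)phenyl N-isopropylcarbamate | C=C(C)[C@H](CCC(C)(C)OCOC)Cc1c(OCOC)cc(OCOC)cc1OC(=O)NC(C)C
F4 | step 15 | N-(tert-butyldimethylsilyl) derivative of F3 (formed in situ) | C=C(C)[C@H](CCC(C)(C)OCOC)Cc1c(OCOC)cc(OCOC)cc1OC(=O)N(C(C)C)[Si](C)(C)C(C)(C)C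
F5 | step 15 | 6-lithio derivative of F4 (formed in situ) | C=C(C)[C@H](CCC(C)(C)OCOC)Cc1c(OCOC)cc(OCOC)c([Li])c1OC(=O)N(C(C)C)[Si](C)(C)C(C)(C)C
F6 | step 15 | N-methoxy-N-methyl-3-[2,4-bis(methoxymethoxy)phenyl]prop-2-ynamide | CON(C)C(=O)C#Cc1ccc(OCOC)cc1OCOC
F7 | step 15 | 2-{3-[2,4-bis(methoxymethoxy)phenyl]prop-2-ynoyl}-6-[(2R)-5-(methoxymethoxy)-5-methyl-2-(prop-1-en-2-yl)hexyl]-3,5-bis(methoxymethoxy)phenyl N-isopropylcarbamate | C=C(C)[C@H](CCC(C)(C)OCOC)Cc1c(OCOC)cc(OCOC)c(C(=O)C#Cc2ccc(OCOC)cc2OCOC)c1OC(=O)NC(C)C
F8 | step 10 | [(2S)-5-(methoxymethoxy)-5-methyl-2-(prop-1-en-2-yl)hexyl]lithium (formed in situ) | C=C(C)[C@H](CCC(C)(C)OCOC)C[Li]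
F9 | step 10 | lithium B-methoxy-B-[(2S)-5-(methoxymethoxy)-5-methyl-2-(prop-1-en-2-yl)hexyl]-9-borabicyclo[3.3.1]nonan-9-uide (formed in situ) | [Li+].C=C(C)[C@H](CCC(C)(C)OCOC)C[B-]1(OC)C2CCCC1CCC2
F0 | step 16 | none | none
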